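**Plan**
- Retrosynthesis: the three silyl ethers come off last. Ring C is cut at C2–C3, giving an ortho-methoxy benzil whose methoxy carbon is C2. The benzil is cut at C4–C4a (ring A aryllithium plus ring B arylacetic N-methoxy-N-methylamide, C3 oxidised afterwards), and the prenyl–aryl bonds at C6 and C8 are cut last.
- Forward: ring A is iodinated and prenylated, joined to the ring B acetamide at C4, C3 is oxidised to the ketone, and ring C (the only ring made) is closed by light.
- Enabling feature: C2 is an unsubstituted CH2 held between O1 and the hydroxylated quaternary C3, which sits next to the C4 ketone. A methoxy group on ring A beside a 1,2-diketone gives exactly this array when one methoxy hydrogen moves to the C3 oxygen and the two radical centres join.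
- Stereochemistry: C3, the only stereocentre, is created in step 8 as a racemate, because no chiral element is present and a Lewis acid on the dicarbonyl would block the lone pair that has to abstract. The (3R)-enantiomer is separated on a chiral stationary phase in step 9 and carried through desilylation unchanged.

Key step: step 8

TBS = tert-butyldimethylsilyl; prenyl = 3-methylbut-2-en-1-yl; atom numbers are those of the chroman-4-one of the target.

**Step 1**
Reactants: 1 4-bromo-3-methoxyphenol
Product: 2 4-bromo-2,6-diiodo-3-methoxyphenol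
Conditions: N-iodosuccinimide (2.1 equiv), TsOH·H2O (10 mol%), MeCN, 0 °C → rt
Reagents that add atoms: N-iodosuccinimide, O=C1CCC(=O)N1I
Why: Electrophilic aromatic iodination of a phenol whose para position is blocked by bromine should go to both ortho positions, the only ring carbons activated by the hydroxyl and the methoxy group together.

**Step 2**
Reactants: 2 4-bromo-2,6-diiodo-3-methoxyphenol
Product: 3 (4-bromo-2,6-diiodo-3-methoxyphenoxy)(tert-butyl)dimethylsilane
Conditions: TBSCl, imidazole, DMF, rt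
Reagents that add atoms: tert-butyldimethylsilyl chloride, CC(C)(C)[Si](C)(C)Cl
Why: Silyl ether formation masks the acidic diiodophenol for the cross-coupling and the organolithium step with a group that has no C–H bond next to oxygen and leaves under fluoride.

**Step 3**
Reactants: 3 (4-bromo-2,6-diiodo-3-methoxyphenoxy)(tert-butyl)dimethylsilane; 4 tributyl(3-methylbut-2-en-1-yl)stannane (2.2 equiv)
Product: 5 [4-bromo-3-methoxy-2,6-bis(3-methylbut-2-en-1-yl)phenoxy](tert-butyl)dimethylsilane
Conditions: Pd(PPh3)4 (10 mol%), toluene, 90 °C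
Reagents that add atoms: none
Why: In this twofold Stille coupling zerovalent palladium should insert into the two C–I bonds well before the electron-rich C–Br bond, and reductive elimination at the unsubstituted terminus of the aryl(prenyl)palladium intermediate should give the linear prenyl groups.

**Step 4**
Reactants: 6 (2,4-dihydroxyphenyl)acetic acid
Product: 8 2-(2,4-dihydroxyphenyl)-N-methoxy-N-methylacetamide, via 6-hydroxybenzofuran-2(3H)-one 7 (not isolated)
Conditions: EDC·HCl, DMAP (5 mol%), DMF, 0 °C → rt; then MeNH(OMe)·HCl, N-methylmorpholine, 40 °C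
Reagents that add atoms: N,O-dimethylhydroxylamine hydrochloride, CNOC.Cl
Why: Steglich-type lactonisation followed by aminolysis: carbodiimide activation should close the ortho-hydroxy acid to the five-membered aryl lactone 7, an activated ester that the hydroxylamine opens to the amide, so the phenols need no protection here.

**Step 5**
Reactants: 8 2-(2,4-dihydroxyphenyl)-N-methoxy-N-methylacetamide
Product: 9 2-[2,4-bis(tert-butyldimethylsilyloxy)phenyl]-N-methoxy-N-methylacetamide
Conditions: TBSCl (2.4 equiv), imidazole, DMF, rt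
Reagents that add atoms: tert-butyldimethylsilyl chloride, CC(C)(C)[Si](C)(C)Cl
Why: Silyl ether formation on both phenols gives groups that survive the organolithium step, offer the excited diketone no C–H bond next to oxygen on ring B, and leave under fluoride.

**Step 6**
Reactants: 5 [4-bromo-3-methoxy-2,6-bis(3-methylbut-2-en-1-yl)phenoxy](tert-butyl)dimethylsilane; 9 2-[2,4-bis(tert-butyldimethylsilyloxy)phenyl]-N-methoxy-N-methylacetamide
Product: 12 2-[2,4-bis(TBSO)phenyl]-1-[4-(TBSO)-2-methoxy-3,5-diprenylphenyl]ethan-1-one, via aryllithium 10 (not isolated), via lithium hemiaminal alkoxide 11 (not isolated)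
Conditions: n-BuLi, THF, −78 °C; then 9, −78 → −20 °C; aq. NH4Cl
Reagents that add atoms: none
Why: Bromine–lithium exchange beside the methoxy group and Weinreb ketone synthesis: aryllithium 10 should add once to the amide, and the chelated adduct 11 holds until work-up so the ketone is not attacked again.

**Step 7**
Reactants: 12 2-[2,4-bis(TBSO)phenyl]-1-[4-(TBSO)-2-methoxy-3,5-diprenylphenyl]ethan-1-one
Product: 14 1-[2,4-bis(TBSO)phenyl]-2-[4-(TBSO)-2-methoxy-3,5-diprenylphenyl]ethane-1,2-dione, via α-hydroperoxy ketone 13 (not isolated)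
Conditions: DABCO (0.5 equiv), air, 4 Å molecular sieves, DMF, 90 °C
Reagents that add atoms: dioxygen, O=O
Why: Amine-catalysed autoxidation of a deoxybenzoin: the enol of the doubly activated C3 methylene should take up O2, and hydroperoxide 13 loses water (Kornblum–DeLaMare-type) to the 1,2-diketone, while the non-acidic prenyl C–H bonds are left alone.

**Step 8**
Reactants: 14 1-[2,4-bis(TBSO)phenyl]-2-[4-(TBSO)-2-methoxy-3,5-diprenylphenyl]ethane-1,2-dione
Product: 16 rac-3-[2,4-bis(TBSO)phenyl]-7-(TBSO)-3-hydroxy-6,8-diprenyl-2,3-dihydro-4H-chromen-4-one, via triplet 1,6-biradical 15 (not isolated)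
Conditions: hν (427 nm LEDs), degassed PhCF3 (0.005 M), 20 °C
Reagents that add atoms: none
Why: Proposed new method: light of 427 nm should be absorbed only by the n,π* band of the 1,2-diketone; in its planar s-trans triplet O3 lies on the ring A side, where the methoxy group, pushed out of the ring plane by its two ortho neighbours, can hand a hydrogen atom to O3 through an eight-membered transition state, giving biradical 15 (O1–CH2 radical and C3 ketyl, the ketyl spin on C3 and O4 but not on C4). The closest known reaction type is the Norrish–Yang photocyclisation of ortho-alkylaryl 1,2-diketones to 2-hydroxyindan-1-ones and of ortho-alkoxyaryl ketones to benzofuran-3-ols; a methoxy hydrogen donor combined with the distal carbonyl of a benzil is not established. Ring C closes by combination of the two radical centres of the 1,6-biradical after intersystem crossing, which forms C2–C3 in a six-membered ring and keeps the C4 ketone. C3 is the only new stereocentre; nothing in 14 is chiral, and a Lewis acid on the dicarbonyl would occupy the oxygen lone pair that has to abstract, so C3 should form without facial bias as the racemate and its configuration is secured in step 9. The step needs abstraction by O3 and not by O4 (which would end in a 3-aroylbenzofuran-3-ol): lone-pair repulsion should keep O4 turned away from the methoxy oxygen, the silyl ethers of ring B have no C–H bond next to oxygen, and the allylic CH2 groups at C6 and C8 sit too far from either carbonyl oxygen.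

**Step 9**
Reactants: 16 rac-3-[2,4-bis(TBSO)phenyl]-7-(TBSO)-3-hydroxy-6,8-diprenyl-2,3-dihydro-4H-chromen-4-one
Product: 17 (3R)-3-[2,4-bis(TBSO)phenyl]-7-(TBSO)-3-hydroxy-6,8-diprenyl-2,3-dihydro-4H-chromen-4-one
Conditions: preparative HPLC, amylose tris(3,5-dimethylphenylcarbamate) on silica, n-hexane/i-PrOH
Reagents that add atoms: none
Why: Resolution by chromatography on a chiral stationary phase; C3 is quaternary and cannot epimerise, and the (3R)-enantiomer is to be identified by comparing measured and calculated circular dichroism.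

**Step 10**
Reactants: 17 (3R)-3-[2,4-bis(TBSO)phenyl]-7-(TBSO)-3-hydroxy-6,8-diprenyl-2,3-dihydro-4H-chromen-4-one
Product: 18 (3R)-3-(2,4-dihydroxyphenyl)-3,7-dihydroxy-6,8-bis(3-methylbut-2-en-1-yl)-2,3-dihydro-4H-chromen-4-one
Conditions: Bu4NF (3.3 equiv), AcOH (3.5 equiv), THF, 0 °C
Reagents that add atoms: none
Why: Fluoride cleavage of the three aryl silyl ethers, buffered with acetic acid so that the phenoxides are protonated at once; the tertiary α-ketol sees no free base, no acid is present that could cyclise a prenyl group onto the neighbouring phenol, and C3 is untouched.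

**Compound list**
1 | 4-bromo-3-methoxyphenol | COc1cc(O)ccc1Br | starting material
2 | 4-bromo-2,6-diiodo-3-methoxyphenol | COc1c(Br)cc(I)c(O)c1I | intermediate
3 | (4-bromo-2,6-diiodo-3-methoxyphenoxy)(tert-butyl)dimethylsilane | COc1c(Br)cc(I)c(O[Si](C)(C)C(C)(C)C)c1I | intermediate
4 | tributyl(3-methylbut-2-en-1-yl)stannane | CCCC[Sn](CCCC)(CCCC)CC=C(C)C | starting material
5 | [4-bromo-3-methoxy-2,6-bis(3-methylbut-2-en-1-yl)phenoxy](tert-butyl)dimethylsilane | COc1c(Br)cc(CC=C(C)C)c(O[Si](C)(C)C(C)(C)C)c1CC=C(C)C | intermediate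
6 | (2,4-dihydroxyphenyl)acetic acid | O=C(O)Cc1ccc(O)cc1O | starting material
7 | 6-hydroxybenzofuran-2(3H)-one | O=C1Cc2ccc(O)cc2O1 | intermediate
8 | 2-(2,4-dihydroxyphenyl)-N-methoxy-N-methylacetamide | CON(C)C(=O)Cc1ccc(O)cc1O | intermediate
9 | 2-[2,4-bis(tert-butyldimethylsilyloxy)phenyl]-N-methoxy-N-methylacetamide | CON(C)C(=O)Cc1ccc(O[Si](C)(C)C(C)(C)C)cc1O[Si](C)(C)C(C)(C)C | intermediate
10 | [4-(tert-butyldimethylsilyloxy)-2-methoxy-3,5-bis(3-methylbut-2-en-1-yl)phenyl]lithium | COc1c([Li])cc(CC=C(C)C)c(O[Si](C)(C)C(C)(C)C)c1CC=C(C)C | intermediate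
11 | lithium 2-[2,4-bis(TBSO)phenyl]-1-[4-(TBSO)-2-methoxy-3,5-diprenylphenyl]-1-[methoxy(methyl)amino]ethan-1-olate (racemic) | COc1c(C(O[Li])(Cc2ccc(O[Si](C)(C)C(C)(C)C)cc2O[Si](C)(C)C(C)(C)C)N(C)OC)cc(CC=C(C)C)c(O[Si](C)(C)C(C)(C)C)c1CC=C(C)C | intermediate
12 | 2-[2,4-bis(TBSO)phenyl]-1-[4-(TBSO)-2-methoxy-3,5-diprenylphenyl]ethan-1-one | COc1c(C(=O)Cc2ccc(O[Si](C)(C)C(C)(C)C)cc2O[Si](C)(C)C(C)(C)C)cc(CC=C(C)C)c(O[Si](C)(C)C(C)(C)C)c1CC=C(C)C | intermediate
13 | 2-[2,4-bis(TBSO)phenyl]-2-hydroperoxy-1-[4-(TBSO)-2-methoxy-3,5-diprenylphenyl]ethan-1-one (racemic) | COc1c(C(=O)C(OO)c2ccc(O[Si](C)(C)C(C)(C)C)cc2O[Si](C)(C)C(C)(C)C)cc(CC=C(C)C)c(O[Si](C)(C)C(C)(C)C)c1CC=C(C)C | intermediate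
14 | 1-[2,4-bis(TBSO)phenyl]-2-[4-(TBSO)-2-methoxy-3,5-diprenylphenyl]ethane-1,2-dione | COc1c(C(=O)C(=O)c2ccc(O[Si](C)(C)C(C)(C)C)cc2O[Si](C)(C)C(C)(C)C)cc(CC=C(C)C)c(O[Si](C)(C)C(C)(C)C)c1CC=C(C)C | intermediate
15 | triplet 1,6-biradical from 14 (aryloxymethyl radical on O1 and hydroxy(aryl)methyl radical at C3) | [CH2]Oc1c(C(=O)[C](O)c2ccc(O[Si](C)(C)C(C)(C)C)cc2O[Si](C)(C)C(C)(C)C)cc(CC=C(C)C)c(O[Si](C)(C)C(C)(C)C)c1CC=C(C)C | intermediate
16 | rac-3-[2,4-bis(TBSO)phenyl]-7-(TBSO)-3-hydroxy-6,8-diprenyl-2,3-dihydro-4H-chromen-4-one | CC(C)=CCc1cc2c(c(CC=C(C)C)c1O[Si](C)(C)C(C)(C)C)OCC(O)(c1ccc(O[Si](C)(C)C(C)(C)C)cc1O[Si](C)(C)C(C)(C)C)C2=O | intermediate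
17 | (3R)-3-[2,4-bis(TBSO)phenyl]-7-(TBSO)-3-hydroxy-6,8-diprenyl-2,3-dihydro-4H-chromen-4-one | CC(C)=CCc1cc2c(c(CC=C(C)C)c1O[Si](C)(C)C(C)(C)C)OC[C@](O)(c1ccc(O[Si](C)(C)C(C)(C)C)cc1O[Si](C)(C)C(C)(C)C)C2=O | intermediate
18 | (3R)-3-(2,4-dihydroxyphenyl)-3,7-dihydroxy-6,8-bis(3-methylbut-2-en-1-yl)-2,3-dihydro-4H-chromen-4-one | CC(C)=CCc1cc2c(c(CC=C(C)C)c1O)OC[C@](O)(c1ccc(O)cc1O)C2=O | target

**Step count**
Total: 10 steps. Longest linear sequence: 8 steps (from 1 through steps 1, 2, 3, 6, 7, 8, 9, 10).

**Steps most likely to fail**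

1. Step 8 (Proposed new method). Hydrogen transfer to O4 instead of O3, or quenching of the diketone triplet by the prenyl double bonds, would divert or stall ring closure. The fallback uses known chemistry, sets out from 12 and returns at 16. BCl3 (CH2Cl2, −78 °C) should remove the methyl ether ortho to the ketone by chelation and give the ortho-hydroxy deoxybenzoin F1. Me2NCH(OMe)2 in warm toluene closes it to the isoflavone F2. LiBH(s-Bu)3 (THF, −78 °C) reduces the C2–C3 double bond to the isoflavanone F3. Its enolate, made with KN(SiMe3)2 at −78 °C, is hydroxylated at C3 by 2-(phenylsulfonyl)-3-phenyloxaziridine to racemic 16, after which steps 9 and 10 follow.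

2. Step 7. Loss of the ring B silyl groups in warm basic DMF, or over-oxidation with cleavage of the C3–C4 bond, would erode the diketone. The fallback sets out from 12 and returns at 14. The enolate (LiN(SiMe3)2, THF, −78 °C) is brominated with N-bromosuccinimide to the α-bromo ketone F4, and Kornblum oxidation (DMSO, NaHCO3, 40 °C) then gives 14 without oxygen or amine base.

3. Step 3. Sluggish coupling at the iodide flanked by two oxygen substituents, insertion into the C–Br bond, or allyl transposition to the branched isomer would spoil the diprenylation. The fallback sets out from 1 and returns at 5. The sodium phenoxide of 1 (NaH, toluene) is alkylated at carbon, ortho to oxygen, with prenyl bromide in two rounds to 4-bromo-3-methoxy-2,6-diprenylphenol F5, and TBSCl with imidazole then gives 5; iodination and cross-coupling are avoided altogether.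

**Further compounds**
F1 | step 8 | 2-[2,4-bis(TBSO)phenyl]-1-[4-(TBSO)-2-hydroxy-3,5-diprenylphenyl]ethan-1-one | Oc1c(C(=O)Cc2ccc(O[Si](C)(C)C(C)(C)C)cc2O[Si](C)(C)C(C)(C)C)cc(CC=C(C)C)c(O[Si](C)(C)C(C)(C)C)c1CC=C(C)C
F2 | step 8 | 3-[2,4-bis(TBSO)phenyl]-7-(TBSO)-6,8-diprenyl-4H-chromen-4-one | CC(C)=CCc1cc2c(c(CC=C(C)C)c1O[Si](C)(C)C(C)(C)C)OC=C(c1ccc(O[Si](C)(C)C(C)(C)C)cc1O[Si](C)(C)C(C)(C)C)C2=O
F3 | step 8 | rac-3-[2,4-bis(TBSO)phenyl]-7-(TBSO)-6,8-diprenyl-2,3-dihydro-4H-chromen-4-one | CC(C)=CCc1cc2c(c(CC=C(C)C)c1O[Si](C)(C)C(C)(C)C)OCC(c1ccc(O[Si](C)(C)C(C)(C)C)cc1O[Si](C)(C)C(C)(C)C)C2=O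
F4 | step 7 | rac-2-[2,4-bis(TBSO)phenyl]-2-bromo-1-[4-(TBSO)-2-methoxy-3,5-diprenylphenyl]ethan-1-one | COc1c(C(=O)C(Br)c2ccc(O[Si](C)(C)C(C)(C)C)cc2O[Si](C)(C)C(C)(C)C)cc(CC=C(C)C)c(O[Si](C)(C)C(C)(C)C)c1CC=C(C)C
F5 | step 3 | 4-bromo-3-methoxy-2,6-bis(3-methylbut-2-en-1-yl)phenol | COc1c(Br)cc(CC=C(C)C)c(O)c1CC=C(C)C
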